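**Plan**

- Retrosynthesis, in order: the four phenol protecting groups; the C3′–OH bond (allylic C–H hydroxylation); the C2′=CH2 bond (from a C2′ ketone); the C6–CH2 bond between flavone ring A and the cyclohexane unit; the C2′ carbinol hydrogen (enantioselective ketone reduction); the gem-dimethyl and methylidene carbons of a bought cyclohexenone.
- Forward: 3-methylcyclohex-2-en-1-one → 2-methylidene ketone → (R)-allylic alcohol (steps 1–3); luteolin → 6-iodo tetra-MOM ether (steps 4–6); union at C6–CH2 by a Heck arylation that ends as the ketone (step 7); methylenation, allylic hydroxylation, deprotection (steps 8–10). No ring is built; both ring systems are bought.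
- Enabling feature: the methylidene carbon C2′ is the ring neighbour of C1′, which carries the CH2 link to C6 of ring A. Written as a carbinol, C2′ makes that CH2 the terminus of an allylic alcohol that accepts an aryl–palladium, and the quaternary C6′ (CMe2) leaves the carbinol hydrogen as the only ring hydrogen that can migrate. In ring A, C6 lies between O5 (hydrogen-bonded to the C4 carbonyl) and O7, which directs iodination to C6.
- Stereochemistry: the C2′ carbinol is a temporary stereocentre set by CBS reduction; the key step passes its configuration to C1′ by a suprafacial 1,2-hydrogen shift and consumes it. C3′ is then set relative to C1′ by SeO2 hydroxylation anti to the C1′ substituent.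

Key step: step 7

Remark: cyclohexane carbons carry primed numbers in every intermediate (C1′ = CH with the CH2 link, C2′ = methylidene, carbonyl or carbinol carbon, C3′ = carbinol carbon of the target, C6′ = CMe2); flavone positions carry plain numbers; MOM = CH2OCH3; all named reagents are taken as commercial.

Step 1
Reactants: 1 3-methylcyclohex-2-en-1-one
Product: 3 racemic 2-[(dimethylamino)methyl]-3,3-dimethylcyclohexan-1-one, via lithium 3,3-dimethylcyclohex-1-en-1-olate 2 (not isolated)
Conditions: Me2CuLi (from MeLi, CuI), Et2O, 0 °C; then CH2=NMe2+ I−, THF, −78 °C → rt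
Reagents that add atoms: lithium dimethylcuprate, [Li+].C[Cu-]C (made in the flask from methyllithium, C[Li], and copper(I) iodide); N,N-dimethylmethyleneiminium iodide (Eschenmoser's salt), C=[N+](C)C.[I-]
Why: Conjugate addition of the Gilman cuprate to the β-methyl enone builds the gem-dimethyl carbon and leaves the enolate on the hindered side, where Eschenmoser's salt traps it (Mannich reaction of a preformed enolate); the stereocentre formed here is racemic and is removed again in step 2.

Step 2
Reactants: 3 racemic 2-[(dimethylamino)methyl]-3,3-dimethylcyclohexan-1-one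
Product: 5 enone 3,3-dimethyl-2-methylidenecyclohexan-1-one, via [(2,2-dimethyl-6-oxocyclohexyl)methyl]trimethylammonium iodide 4 (not isolated)
Conditions: MeI, Et2O, rt; then aq. NaHCO3, CH2Cl2, rt
Reagents that add atoms: iodomethane, CI (its carbon is carried only by intermediate 4 and leaves again as trimethylamine)
Why: Exhaustive N-methylation turns the amine into a leaving group and mild base then effects E1cB (Hofmann-type) elimination of the β-ammonio ketone to the exocyclic enone, which is used at once because it dimerises on standing.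

Step 3
Reactants: 5 enone 3,3-dimethyl-2-methylidenecyclohexan-1-one
Product: 6 (1R)-3,3-dimethyl-2-methylidenecyclohexan-1-ol
Conditions: (S)-Me-CBS (15 mol%), catecholborane, toluene, −78 °C; aq. NaOH work-up
Reagents that add atoms: none
Why: Corey–Bakshi–Shibata reduction: the oxazaborolidine holds the carbonyl oxygen anti to the larger α-methylidene side and delivers hydride to one face, which with the (S)-catalyst should give the (1R)-carbinol (the same sense as acetophenone to (R)-1-phenylethanol), while catecholborane at −78 °C reduces only the carbonyl group and not the alkene.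

Step 4
Reactants: 7 luteolin (5,7,3′,4′-tetrahydroxyflavone)
Product: 8 7,3′,4′-tri-O-MOM-luteolin (5-OH free)
Conditions: MOMCl (3.3 equiv), i-Pr2NEt, DMF/CH2Cl2, 0 °C → rt
Reagents that add atoms: chloromethyl methyl ether, COCCl
Why: Base-mediated O-alkylation (MOM ether formation) of the three free phenols; the 5-OH is hydrogen-bonded to the C4 carbonyl and is the least reactive, so it stays free with 3.3 equivalents of reagent.

Step 5
Reactants: 8 7,3′,4′-tri-O-MOM-luteolin
Product: 9 6-iodo-7,3′,4′-tri-O-MOM-luteolin (5-OH free)
Conditions: BnMe3N+ ICl2−, CaCO3, CH2Cl2/MeOH, rt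
Reagents that add atoms: benzyltrimethylammonium dichloroiodate, C[N+](C)(C)Cc1ccccc1.Cl[I-]Cl
Why: Electrophilic aromatic iodination: in 5-hydroxy-7-alkoxyflavones the free chelated 5-OH directs the iodonium equivalent to its ortho position C6 and not to C8, the established way to 6-iodoflavones, and CaCO3 takes up the HCl so that the MOM ethers survive.

Step 6
Reactants: 9 6-iodo-7,3′,4′-tri-O-MOM-luteolin
Product: 10 6-iodo-5,7,3′,4′-tetra-O-MOM-luteolin
Conditions: NaH, MOMCl, DMF, 0 °C → rt
Reagents that add atoms: chloromethyl methyl ether, COCCl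
Why: Deprotonation of the chelated phenol with NaH and O-alkylation (MOM ether formation) removes the acidic ortho-hydroxyl, which could otherwise trap the arylpalladium intermediate of step 7 as a cyclic ether.

Step 7
Reactants: 10 6-iodo-5,7,3′,4′-tetra-O-MOM-luteolin; 6 (1R)-3,3-dimethyl-2-methylidenecyclohexan-1-ol (1.5 equiv)
Product: 11 (2S)-3,3-dimethyl-2-[(5,7,3′,4′-tetra-O-MOM-luteolin-6-yl)methyl]cyclohexan-1-one
Conditions: Pd(OAc)2 (10 mol%), n-Bu4NCl, NaHCO3, DMF, 60 °C
Reagents that add atoms: none
Why: Proposed new method: a Mizoroki–Heck reaction with redox relay, in which oxidative addition of the C6–I bond to Pd(0) and syn-carbopalladation of the exocyclic alkene put the aryl group on the terminal CH2 (the new C6–CH2 bond) and palladium on C1′, whose neighbour C6′ is quaternary, so the only ring hydrogen syn to palladium is the carbinol hydrogen at C2′; its β-elimination gives a Pd–H-bound enol, re-insertion returns the same hydrogen to C1′ on the same face, and loss of HPdI from the hydroxyalkyl-palladium gives the ketone. The closest known reactions are the ligand-free, chloride-promoted Heck arylation of allylic alcohols to β-aryl carbonyl compounds, in which the carbinol hydrogen shifts to the neighbouring carbon, and chain-walking relay Heck reactions; what is new is the use of this shift to pass the configuration of a cyclic secondary carbinol on to the adjacent ring carbon. No ring is closed. The new stereocentre C1′ is controlled by the (1R)-carbinol: hydrogen can only arrive on the face that carried the carbinol hydrogen, so the arylmethyl group ends on the former hydroxyl face and the ketone should be (2S), while palladium added on the hydroxyl face has no syn carbinol hydrogen and can only give a styrene-type allylic alcohol, not the enantiomeric ketone. The step needs C6 and not C8 regiochemistry, secured by the iodide; β-hydride elimination towards the carbinol and not the benzylic CH2, favoured by the hydridic α-oxy C–H bond and by the twisted, non-conjugating 2,6-dioxygenated aryl group; and an enol that stays on palladium until re-insertion, which is the unproven point. Chloride-rich, silver-free conditions keep palladium neutral and undirected by the hydroxyl, and bicarbonate is too weak to epimerise the α-centre next to the quaternary carbon.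

Step 8
Reactants: 11 (2S)-3,3-dimethyl-2-[(5,7,3′,4′-tetra-O-MOM-luteolin-6-yl)methyl]cyclohexan-1-one
Product: 12 6-{[(1S)-6,6-dimethyl-2-methylidenecyclohexyl]methyl}-5,7,3′,4′-tetra-O-MOM-luteolin
Conditions: Zn, CH2Br2, TiCl4 (Lombardo reagent), THF/CH2Cl2, 0 °C → rt
Reagents that add atoms: dibromomethane, BrCBr
Why: Takai–Lombardo methylenation: the non-basic Zn/CH2Br2/TiCl4 reagent turns hindered, enolisable ketones into exocyclic alkenes without epimerising the α-stereocentre C1′ and does not touch the vinylogous-ester carbonyl of the flavone.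

Step 9
Reactants: 12 6-{[(1S)-6,6-dimethyl-2-methylidenecyclohexyl]methyl}-5,7,3′,4′-tetra-O-MOM-luteolin
Product: 13 5,7,3′,4′-tetra-O-MOM derivative of the target
Conditions: SeO2 (0.5 equiv), t-BuOOH, CH2Cl2, 0 °C → rt
Reagents that add atoms: selenium dioxide, O=[Se]=O; tert-butyl hydroperoxide, CC(C)(C)OO
Why: Selenium dioxide/t-BuOOH allylic hydroxylation (Riley-type oxidation): the ene reaction at the exocyclic methylidene takes a hydrogen from the ring CH2 at C3′ (CH2 before CH) and the [2,3]-shift of the allylseleninic acid returns oxygen to C3′ on the face opposite the pseudoaxial C1′ arylmethyl group, which should give the trans (3′S) alcohol, as is usual for 2-substituted methylidenecyclohexanes of the labd-8(17)-ene type.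

Step 10
Reactants: 13 5,7,3′,4′-tetra-O-MOM derivative of the target
Product: 14 target
Conditions: HCl (2 M), MeOH/THF, rt → 40 °C
Reagents that add atoms: none
Why: Acid-catalysed acetal exchange with methanol (MOM cleavage) frees the four phenols; the allylic hydroxyl inductively slows protonation of the exocyclic alkene, so that dilute acid near room temperature should leave the alkene, the allylic alcohol and both stereocentres untouched, as in MOM removals on prenylated flavonoids.

**Compound list**

1 | 3-methylcyclohex-2-en-1-one | CC1=CC(=O)CCC1 | starting material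
2 | lithium 3,3-dimethylcyclohex-1-en-1-olate (not isolated) | [Li]OC1=CC(C)(C)CCC1 | intermediate
3 | racemic 2-[(dimethylamino)methyl]-3,3-dimethylcyclohexan-1-one | CN(C)CC1C(=O)CCCC1(C)C | intermediate
4 | [(2,2-dimethyl-6-oxocyclohexyl)methyl]trimethylammonium iodide (not isolated) | C[N+](C)(C)CC1C(=O)CCCC1(C)C.[I-] | intermediate
5 | 3,3-dimethyl-2-methylidenecyclohexan-1-one | C=C1C(=O)CCCC1(C)C | intermediate
6 | (1R)-3,3-dimethyl-2-methylidenecyclohexan-1-ol | O[C@@H]1CCCC(C)(C)C1=C | intermediate
7 | luteolin, 2-(3,4-dihydroxyphenyl)-5,7-dihydroxy-4H-chromen-4-one | O=c1cc(-c2ccc(O)c(O)c2)oc2cc(O)cc(O)c12 | starting material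
8 | 2-[3,4-bis(methoxymethoxy)phenyl]-5-hydroxy-7-(methoxymethoxy)-4H-chromen-4-one | COCOc1cc(O)c2c(=O)cc(-c3ccc(OCOC)c(OCOC)c3)oc2c1 | intermediate
9 | 2-[3,4-bis(methoxymethoxy)phenyl]-5-hydroxy-6-iodo-7-(methoxymethoxy)-4H-chromen-4-one | COCOc1cc2oc(-c3ccc(OCOC)c(OCOC)c3)cc(=O)c2c(O)c1I | intermediate
10 | 2-[3,4-bis(methoxymethoxy)phenyl]-6-iodo-5,7-bis(methoxymethoxy)-4H-chromen-4-one | COCOc1cc2oc(-c3ccc(OCOC)c(OCOC)c3)cc(=O)c2c(OCOC)c1I | intermediate
11 | (2S)-2-({2-[3,4-bis(methoxymethoxy)phenyl]-5,7-bis(methoxymethoxy)-4-oxo-4H-chromen-6-yl}methyl)-3,3-dimethylcyclohexan-1-one | O=C1CCCC(C)(C)[C@@H]1Cc1c(OCOC)cc2oc(-c3ccc(OCOC)c(OCOC)c3)cc(=O)c2c1OCOC | intermediate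
12 | 2-[3,4-bis(methoxymethoxy)phenyl]-6-{[(1S)-6,6-dimethyl-2-methylidenecyclohexyl]methyl}-5,7-bis(methoxymethoxy)-4H-chromen-4-one | C=C1CCCC(C)(C)[C@@H]1Cc1c(OCOC)cc2oc(-c3ccc(OCOC)c(OCOC)c3)cc(=O)c2c1OCOC | intermediate
13 | 2-[3,4-bis(methoxymethoxy)phenyl]-6-{[(1S,3S)-3-hydroxy-6,6-dimethyl-2-methylidenecyclohexyl]methyl}-5,7-bis(methoxymethoxy)-4H-chromen-4-one | C=C1[C@@H](Cc2c(OCOC)cc3oc(-c4ccc(OCOC)c(OCOC)c4)cc(=O)c3c2OCOC)C(C)(C)CC[C@@H]1O | intermediate
14 | 2-(3,4-dihydroxyphenyl)-5,7-dihydroxy-6-{[(1S,3S)-3-hydroxy-6,6-dimethyl-2-methylidenecyclohexyl]methyl}-4H-chromen-4-one | C=C1[C@@H](Cc2c(O)cc3oc(-c4ccc(O)c(O)c4)cc(=O)c3c2O)C(C)(C)CC[C@@H]1O | target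

**Step count:** 10 steps in total. Longest linear sequence: 7 steps (steps 4–10 from luteolin; the other branch, steps 1–3 then 7–10, is also 7).

**Steps most likely to fail**

Step 7 (bears the label). The tetrasubstituted enol may leave the palladium hydride before re-insertion and tautomerise in solution, so that the configuration at C1′ is lost; or carbopalladation may occur on the hydroxyl face and stop at the styrene-type alcohol, so that little ketone forms. The fallback uses only known reaction types, sets out from enone 5 and iodide 10, and comes back at 11. CBS reduction of 5 with the (R)-catalyst should give the enantiomeric alcohol (1S)-3,3-dimethyl-2-methylidenecyclohexan-1-ol F1. Heck arylation of F1 with 10 under cationic, silver-promoted conditions (Pd(OAc)2, Ag2CO3, DMF), which direct palladium to the hydroxyl face and are known to stop at the unsaturated alcohol, should give (1S,2Z)-3,3-dimethyl-2-[(5,7,3′,4′-tetra-O-MOM-luteolin-6-yl)methylidene]cyclohexan-1-ol F2. Hydroxyl-directed hydrogenation with [Ir(cod)(PCy3)(py)]PF6 and H2 in CH2Cl2 adds hydrogen to C1′ from the hydroxyl face and should give the trans alcohol (1S,2S)-3,3-dimethyl-2-[(5,7,3′,4′-tetra-O-MOM-luteolin-6-yl)methyl]cyclohexan-1-ol F3. Dess–Martin oxidation of F3 then gives 11 with the same (2S) configuration.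

Step 9. The allylic alcohol may be over-oxidised to the enone, the C1′ hydrogen may be abstracted in competition, or oxygen may be delivered to both faces of C3′. The fallback sets out from ketone 11 (before step 8) and comes back at 13. Kinetic deprotonation with KHMDS at −78 °C on the CH2 side of the carbonyl should give the potassium enolate of 11 F4. Hydroxylation with 2-(phenylsulfonyl)-3-phenyloxaziridine, anti to the pseudoaxial arylmethyl group, should give the trans hydroxy ketone (2S,6S)-6-hydroxy-3,3-dimethyl-2-[(5,7,3′,4′-tetra-O-MOM-luteolin-6-yl)methyl]cyclohexan-1-one F5. Takai–Lombardo methylenation of F5 with excess reagent, which tolerates the free hydroxyl, should then give 13 directly.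

Step 8. Addition to the hindered carbonyl may be slow, and long exposure to the Lewis-acidic zinc and titanium salts may cleave the chelated 5-O-MOM ether. The fallback sets out from 11 and comes back at 12 by Peterson olefination. Addition of (trimethylsilyl)methyllithium/CeCl3 at −78 °C to the ketone (the flavone carbonyl, a vinylogous ester, is far less electrophilic) should give the β-hydroxysilane (2S)-3,3-dimethyl-2-[(5,7,3′,4′-tetra-O-MOM-luteolin-6-yl)methyl]-1-[(trimethylsilyl)methyl]cyclohexan-1-ol F6 as a mixture of carbinol epimers. Syn-elimination with KH in THF then gives 12.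

Further compounds
F1 | step 7 | (1S)-3,3-dimethyl-2-methylidenecyclohexan-1-ol | O[C@H]1CCCC(C)(C)C1=C
F2 | step 7 | (1S,2Z)-2-({2-[3,4-bis(methoxymethoxy)phenyl]-5,7-bis(methoxymethoxy)-4-oxo-4H-chromen-6-yl}methylidene)-3,3-dimethylcyclohexan-1-ol | O[C@H]1CCCC(C)(C)/C1=C/c1c(OCOC)cc2oc(-c3ccc(OCOC)c(OCOC)c3)cc(=O)c2c1OCOC
F3 | step 7 | (1S,2S)-2-({2-[3,4-bis(methoxymethoxy)phenyl]-5,7-bis(methoxymethoxy)-4-oxo-4H-chromen-6-yl}methyl)-3,3-dimethylcyclohexan-1-ol | O[C@H]1CCCC(C)(C)[C@@H]1Cc1c(OCOC)cc2oc(-c3ccc(OCOC)c(OCOC)c3)cc(=O)c2c1OCOC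
F4 | step 9 | potassium enolate of 11, potassium (6S)-6-({2-[3,4-bis(methoxymethoxy)phenyl]-5,7-bis(methoxymethoxy)-4-oxo-4H-chromen-6-yl}methyl)-5,5-dimethylcyclohex-1-en-1-olate | [K]OC1=CCCC(C)(C)[C@@H]1Cc1c(OCOC)cc2oc(-c3ccc(OCOC)c(OCOC)c3)cc(=O)c2c1OCOC
F5 | step 9 | (2S,6S)-2-({2-[3,4-bis(methoxymethoxy)phenyl]-5,7-bis(methoxymethoxy)-4-oxo-4H-chromen-6-yl}methyl)-6-hydroxy-3,3-dimethylcyclohexan-1-one | O=C1[C@@H](O)CCC(C)(C)[C@@H]1Cc1c(OCOC)cc2oc(-c3ccc(OCOC)c(OCOC)c3)cc(=O)c2c1OCOC
F6 | step 8 | (2S)-2-({2-[3,4-bis(methoxymethoxy)phenyl]-5,7-bis(methoxymethoxy)-4-oxo-4H-chromen-6-yl}methyl)-3,3-dimethyl-1-[(trimethylsilyl)methyl]cyclohexan-1-ol (carbinol epimers) | C[Si](C)(C)CC1(O)CCCC(C)(C)[C@@H]1Cc1c(OCOC)cc2oc(-c3ccc(OCOC)c(OCOC)c3)cc(=O)c2c1OCOC
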